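**Retrosynthetic overview**
1. Target 7 ← O-debenzylation of 4'-benzyloxyflavone 6, so the free phenol is unmasked last.
2. Ring C of 6 ← I2/DMSO oxidative cyclisation of 2'-hydroxychalcone 4 (O1–C2 bond, then C2=C3 dehydrogenation).
3. Chalcone 4 ← Claisen–Schmidt condensation of acetophenone 1 (ring A with all four OMe) with aldehyde 2 (ring B).
4. Rings A and B are bought intact; only the pyranone ring C is built (step 2).

Assumption: the target is achiral (no stereocentre), so "single enantiomer" places no demand; 2'-hydroxy-3',4',5',6'-tetramethoxyacetophenone (CAS 3162-28-5) and 4-(benzyloxy)benzaldehyde are taken as catalogue compounds.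

**Route**

Step 1
Reactants: 1 2'-hydroxy-3',4',5',6'-tetramethoxyacetophenone; 2 4-(benzyloxy)benzaldehyde
Product: 4 (E)-4-benzyloxy-2'-hydroxy-3',4',5',6'-tetramethoxychalcone, via β-hydroxy ketone aldol adduct 3 (not isolated)
Conditions: KOH (50% aq, 10 equiv), EtOH, rt, 48 h; then 2 M HCl, 0 °C
Reagents that add atoms: none
Why: Claisen–Schmidt (crossed aldol) condensation in which only the methyl ketone can enolise and the aldehyde cannot self-condense, and E1cB dehydration of the aldol gives the conjugated E-enone with no stereocentre remaining.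

Step 2
Reactants: 4 (E)-4-benzyloxy-2'-hydroxy-3',4',5',6'-tetramethoxychalcone
Product: 6 4'-benzyloxy-5,6,7,8-tetramethoxyflavone, via racemic flavanone 5 (not isolated)
Conditions: I2 (10 mol%), DMSO, 130 °C, 3 h; aq. Na2S2O3 wash, recrystallise from EtOH
Reagents that add atoms: none
Why: I2/DMSO oxidative cyclisation, in which intramolecular oxa-Michael addition of the 2'-phenol gives the flavanone and iodine-mediated dehydrogenation (DMSO as terminal oxidant) gives the flavone, erasing the transient C2 stereocentre.

Step 3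
Reactants: 6 4'-benzyloxy-5,6,7,8-tetramethoxyflavone
Product: 7 4'-hydroxy-5,6,7,8-tetramethoxyflavone
Conditions: H2 (1 atm), 10% Pd/C, EtOAc/MeOH 1:1, rt, 3 h
Reagents that add atoms: none
Why: Pd-catalysed hydrogenolysis cleaves the benzylic C–O bond to free the phenol, while the aryl methyl ethers and the chromone C2=C3 bond are inert at 1 atm and room temperature.

**Compound list**
1 | 2'-hydroxy-3',4',5',6'-tetramethoxyacetophenone | CC(=O)c1c(O)c(OC)c(OC)c(OC)c1OC | starting material
2 | 4-(benzyloxy)benzaldehyde | O=Cc1ccc(OCc2ccccc2)cc1 | starting material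
3 | 3-[4-(benzyloxy)phenyl]-3-hydroxy-1-(2-hydroxy-3,4,5,6-tetramethoxyphenyl)propan-1-one (racemic aldol adduct) | COc1c(OC)c(OC)c(O)c(C(=O)CC(O)c2ccc(OCc3ccccc3)cc2)c1OC | intermediate (not isolated)
4 | (E)-4-benzyloxy-2'-hydroxy-3',4',5',6'-tetramethoxychalcone | COc1c(OC)c(OC)c(O)c(C(=O)/C=C/c2ccc(OCc3ccccc3)cc2)c1OC | intermediate
5 | 2-[4-(benzyloxy)phenyl]-5,6,7,8-tetramethoxychroman-4-one (racemic flavanone) | COc1c(OC)c(OC)c2OC(c3ccc(OCc4ccccc4)cc3)CC(=O)c2c1OC | intermediate (not isolated)
6 | 4'-benzyloxy-5,6,7,8-tetramethoxyflavone | COc1c(OC)c(OC)c2c(=O)cc(-c3ccc(OCc4ccccc4)cc3)oc2c1OC | intermediate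
7 | 4'-hydroxy-5,6,7,8-tetramethoxyflavone | COc1c(OC)c(OC)c2c(=O)cc(-c3ccc(O)cc3)oc2c1OC | target

**Totals**
Total step count: 3. Longest linear sequence: 3 steps (1 → 4 → 6 → 7).

**Steps most likely to fail, with fallbacks**

Step 2 (most likely). The risks are stalling at flavanone 5 and HI-induced loss of the peri 5-OMe or of the benzyl group at 130 °C. The fallback sets out from chalcone 4 and comes back at flavone 6. It separates ring closure from oxidation: 4 is cyclised with NaOAc in refluxing EtOH to flavanone 5, which is isolated this time, and 5 is dehydrogenated with DDQ in refluxing dioxane to give 6 under non-acidic, iodide-free conditions. No compound outside the list is made (F0).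

Step 1. The acetyl group of 1 is flanked by two ortho substituents, so the condensation may be slow, with Cannizzaro loss of 2 competing. The fallback sets out from 1 and comes back at 6, bypassing chalcone 4 and step 2 by a Baker–Venkataraman sequence. The phenol of 1 is acylated with commercial 4-(benzyloxy)benzoyl chloride (pyridine, cat. DMAP, rt) to give 2-acetyl-3,4,5,6-tetramethoxyphenyl 4-(benzyloxy)benzoate F1. KOH in pyridine at 50 °C then effects the O→C acyl shift to 1-[4-(benzyloxy)phenyl]-3-(2-hydroxy-3,4,5,6-tetramethoxyphenyl)propane-1,3-dione F2. Cyclodehydration of F2 with catalytic p-TsOH in refluxing toluene gives flavone 6.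

Step 3. The risks are catalyst poisoning by traces of iodine or sulfur from step 2 and over-reduction of the C2=C3 bond. The fallback sets out from 1 and comes back at 7, replacing the benzyl group with an acid-labile acetal so that no reductive step is needed. Ketone 1 is condensed with commercial 4-(methoxymethoxy)benzaldehyde under the step 1 conditions to give (E)-2'-hydroxy-3',4',5',6'-tetramethoxy-4-(methoxymethoxy)chalcone F3. I2/DMSO cyclisation as in step 2 gives 5,6,7,8-tetramethoxy-4'-(methoxymethoxy)flavone F4. Treatment of F4 with 2 M HCl in MeOH at 50 °C gives 7; any acetal already lost during the I2/DMSO step converges on the same product.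

**Further compounds**
F1 | step 1 | 2-acetyl-3,4,5,6-tetramethoxyphenyl 4-(benzyloxy)benzoate | CC(=O)c1c(OC(=O)c2ccc(OCc3ccccc3)cc2)c(OC)c(OC)c(OC)c1OC
F2 | step 1 | 1-[4-(benzyloxy)phenyl]-3-(2-hydroxy-3,4,5,6-tetramethoxyphenyl)propane-1,3-dione | COc1c(OC)c(OC)c(O)c(C(=O)CC(=O)c2ccc(OCc3ccccc3)cc2)c1OC
F0 | step 2 | none | none
F3 | step 3 | (E)-2'-hydroxy-3',4',5',6'-tetramethoxy-4-(methoxymethoxy)chalcone | COCOc1ccc(/C=C/C(=O)c2c(O)c(OC)c(OC)c(OC)c2OC)cc1
F4 | step 3 | 5,6,7,8-tetramethoxy-4'-(methoxymethoxy)flavone | COCOc1ccc(-c2cc(=O)c3c(OC)c(OC)c(OC)c(OC)c3o2)cc1
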